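Atoms are numbered round the dioxabicyclooctane: C1 carries the acetate, C2 the guaiacyl ring, then O3, C4H2, bridgehead C5–H, C6 with the veratryl ring, O7 and C8H2. O3 belongs to ring A, O7 to ring B. The whole plan rests on cutting C2–O3. Of the two benzylic carbons only C2 sits para to a free phenol, so a phenol-specific oxidant can convert C2 alone into the electrophilic end of a p-quinone methide. The C4 hydroxyl then adds, which in one final operation makes C2–O3, closes ring A and sets C2. The substrate is the complete ring B tetrahydrofuran with C1 acetate, unprotected 4-hydroxy-3-methoxybenzyl group and free C4 alcohol.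

Key step: step 15

Assumption: the lactol of step 11 is carried as a mixture of anomers and the quinone methide of step 15 as either double-bond isomer, since neither element survives into the next compound.

Step 1
Reactants: 1 vanillin (4-hydroxy-3-methoxybenzaldehyde)
Product: 2 3-methoxy-4-(triisopropylsilyloxy)benzaldehyde
Conditions: TIPSCl, imidazole, DMF, rt
Reagents that add atoms: triisopropylsilyl chloride, CC(C)[Si](Cl)(C(C)C)C(C)C
Why: Imidazole-promoted O-silylation of the acidic phenol is reliable, and the bulky TIPS ether is chosen because it must outlast amide bases, i-Bu2AlH and cold BF3·OEt2 yet fall to fluoride in step 14.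

Step 2
Reactants: 2 3-methoxy-4-(triisopropylsilyloxy)benzaldehyde
Product: 3 [3-methoxy-4-(triisopropylsilyloxy)phenyl]methanol
Conditions: NaBH4, MeOH, 0 °C
Reagents that add atoms: none
Why: Borohydride reduction of an aromatic aldehyde is fast at 0 °C and does not disturb the hindered aryl silyl ether.

Step 3
Reactants: 3 [3-methoxy-4-(triisopropylsilyloxy)phenyl]methanol
Product: 4 4-(bromomethyl)-2-methoxy-1-(triisopropylsilyloxy)benzene
Conditions: CBr4, PPh3, CH2Cl2, 0 °C
Reagents that add atoms: carbon tetrabromide, BrC(Br)(Br)Br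
Why: The Appel reaction replaces the benzylic hydroxyl by bromide under neutral conditions, which suits an electron-rich, easily ionised benzylic halide that is passed through a short silica plug and used at once.

Step 4
Reactants: 5 (S)-4-benzyl-1,3-oxazolidin-2-one; 6 methyl 4-chloro-4-oxobutanoate
Product: 7 methyl 4-[(4S)-4-benzyl-2-oxo-1,3-oxazolidin-3-yl]-4-oxobutanoate
Conditions: Et3N, DMAP (cat.), CH2Cl2, 0 °C → rt
Reagents that add atoms: none
Why: DMAP-catalysed N-acylation of the oxazolidinone with the acid chloride end of 6 gives the imide and leaves the less electrophilic methyl ester alone.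

Step 5
Reactants: 7 methyl 4-[(4S)-4-benzyl-2-oxo-1,3-oxazolidin-3-yl]-4-oxobutanoate; 8 veratraldehyde (3,4-dimethoxybenzaldehyde)
Product: 11 (4S)-4-benzyl-3-{[(2S,3S)-2-(3,4-dimethoxyphenyl)-5-oxotetrahydrofuran-3-yl]carbonyl}-1,3-oxazolidin-2-one (trans lactone), via Z-dibutylboron enolate 9 (not isolated), via syn-aldol hydroxy ester 10 (not isolated)
Conditions: Bu2BOTf, Et3N, CH2Cl2, 0 °C; 8, −78 → 0 °C; H2O2, MeOH, aq. NaH2PO4/Na2HPO4 (pH 7), 0 °C; PPTS (cat.), CH2Cl2, rt
Reagents that add atoms: none
Why: Evans syn-aldol reaction followed by lactonisation: soft enolisation touches only the imide and gives Z-enolate 9, the chair Zimmerman–Traxler transition state on the enolate face left open by the benzyl group of the (S)-auxiliary sets C5 and C6 in 10, and acyl substitution at the methyl ester by the C6 hydroxyl (5-exo-trig) then gives the lactone in which, as a syn aldol requires, the aryl group and the C4 carbonyl arm are trans.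

Step 6
Reactants: 11 trans lactone imide
Product: 13 (2S,3S)-2-(3,4-dimethoxyphenyl)-5-oxotetrahydrofuran-3-carboxylic acid, via peroxy acid 12 (not isolated)
Conditions: LiOH, H2O2, THF–H2O, 0 °C; aq. Na2SO3; HCl to pH 2
Reagents that add atoms: hydrogen peroxide, OO
Why: Hydroperoxide cleavage of the imide attacks the exocyclic carbonyl selectively and frees auxiliary 5 for recovery, sulfite reduces peroxy acid 12, and acidification recloses any lactone opened by hydroxide, C5 being safe because the trans lactone is also the more stable one.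

Step 7
Reactants: 13 (2S,3S)-2-(3,4-dimethoxyphenyl)-5-oxotetrahydrofuran-3-carboxylic acid
Product: 14 (4R,5S)-5-(3,4-dimethoxyphenyl)-4-(hydroxymethyl)dihydrofuran-2(3H)-one
Conditions: BH3·SMe2, THF, 0 °C → rt; MeOH
Reagents that add atoms: none
Why: Borane reduces a free carboxylic acid through its acyloxyborane much faster than a lactone, and the non-basic medium keeps the new C4 hydroxyl from translactonising onto C8.

Step 8
Reactants: 14 (4R,5S)-5-(3,4-dimethoxyphenyl)-4-(hydroxymethyl)dihydrofuran-2(3H)-one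
Product: 15 (4R,5S)-4-[(tert-butyldimethylsilyloxy)methyl]-5-(3,4-dimethoxyphenyl)dihydrofuran-2(3H)-one
Conditions: TBSCl, imidazole, CH2Cl2, 0 °C → rt
Reagents that add atoms: tert-butyldimethylsilyl chloride, CC(C)(C)[Si](C)(C)Cl
Why: Silylation of the primary alcohol under mild imidazole conditions rules out translactonisation for good and puts the bulk on the C4 arm that is to steer both enolate reactions.

Step 9
Reactants: 15 TBS-protected lactone; 4 4-(bromomethyl)-2-methoxy-1-(triisopropylsilyloxy)benzene
Product: 17 (3S,4R,5S)-4-[(tert-butyldimethylsilyloxy)methyl]-5-(3,4-dimethoxyphenyl)-3-[3-methoxy-4-(triisopropylsilyloxy)benzyl]dihydrofuran-2(3H)-one, via lithium enolate 16 (not isolated)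
Conditions: LiN(SiMe3)2, THF, −78 °C; 4, DMPU, −78 → −30 °C
Reagents that add atoms: none
Why: Alkylation of lactone enolate 16 with the reactive benzylic bromide (SN2) should take place anti to the C4 arm, but the C1 configuration formed here does not matter because C1 is made planar again in step 10.

Step 10
Reactants: 17 α-benzyl lactone
Product: 19 (3S,4R,5S)-4-[(tert-butyldimethylsilyloxy)methyl]-5-(3,4-dimethoxyphenyl)-3-hydroxy-3-[3-methoxy-4-(triisopropylsilyloxy)benzyl]dihydrofuran-2(3H)-one, via potassium enolate 18 (not isolated)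
Conditions: KN(SiMe3)2, THF, −78 °C; 3-phenyl-2-(phenylsulfonyl)oxaziridine, −78 °C; AcOH
Reagents that add atoms: 3-phenyl-2-(phenylsulfonyl)oxaziridine, O=S(=O)(c1ccccc1)N1OC1c1ccccc1
Why: Davis oxidation of the fully substituted enolate 18: the oxaziridine transfers its oxygen to the face of C1 anti to the adjacent CH2OTBS arm, so that the hydroxyl ends up trans and the benzyl group cis to that arm, which is the 1S quaternary centre of the target and the sense seen in α-hydroxylations of α,β-disubstituted butyrolactone lignans.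

Step 11
Reactants: 19 α-hydroxy lactone
Product: 20 (3S,4R,5S)-4-[(tert-butyldimethylsilyloxy)methyl]-5-(3,4-dimethoxyphenyl)-3-[3-methoxy-4-(triisopropylsilyloxy)benzyl]tetrahydrofuran-2,3-diol (lactol, both anomers)
Conditions: i-Bu2AlH (2.5 equiv), CH2Cl2, −78 °C; aq. potassium sodium tartrate
Reagents that add atoms: none
Why: Partial reduction of a lactone with i-Bu2AlH stops at the aluminium hemiacetal at −78 °C, one equivalent being spent on the tertiary hydroxyl, and neither silyl ether is affected.

Step 12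
Reactants: 20 lactol
Product: 21 (3S,4R,5S)-4-[(tert-butyldimethylsilyloxy)methyl]-5-(3,4-dimethoxyphenyl)-3-[3-methoxy-4-(triisopropylsilyloxy)benzyl]tetrahydrofuran-3-ol
Conditions: Et3SiH (5 equiv), BF3·OEt2 (1.5 equiv), CH2Cl2, −78 → −40 °C; aq. NaHCO3 at −40 °C
Reagents that add atoms: none
Why: Ionic reduction of a lactol: BF3·OEt2 ionises the anomeric hydroxyl to the ring B oxocarbenium ion and Et3SiH delivers hydride to C8, and in the cold this acetal-type ionisation should be well ahead of any opening of the C6–O7 benzylic ether, so that C6 is kept.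

Step 13
Reactants: 21 ring B tertiary alcohol
Product: 22 (3S,4R,5S)-4-[(tert-butyldimethylsilyloxy)methyl]-5-(3,4-dimethoxyphenyl)-3-[3-methoxy-4-(triisopropylsilyloxy)benzyl]tetrahydrofuran-3-yl acetate
Conditions: Ac2O, Et3N, DMAP (0.5 equiv), CH2Cl2, rt → 40 °C
Reagents that add atoms: acetic anhydride, CC(=O)OC(C)=O
Why: DMAP-catalysed acylation through the N-acetylpyridinium ion is the standard answer to hindered tertiary alcohols, needs no acid that could open the C6 benzylic ether, and finds no other free hydroxyl in 21.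

Step 14
Reactants: 22 bis-silylated tertiary acetate
Product: 23 (3S,4R,5S)-5-(3,4-dimethoxyphenyl)-3-(4-hydroxy-3-methoxybenzyl)-4-(hydroxymethyl)tetrahydrofuran-3-yl acetate
Conditions: Bu4NF (3 equiv), AcOH (3 equiv), THF, 0 °C → rt
Reagents that add atoms: none
Why: Fluoride cleaves both Si–O bonds in one operation, while the AcOH buffer keeps the freed phenol and C4 alcohol protonated so that the acetate, which moreover stands trans to the C4 arm on ring B, should stay on the C1 oxygen.

Step 15
Reactants: 23 ring B tetrahydrofuran with C1 acetate, free phenol and free C4 alcohol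
Product: 25 (1S,2R,5R,6S)-6-(3,4-dimethoxyphenyl)-2-(4-hydroxy-3-methoxyphenyl)-3,7-dioxabicyclo[3.3.0]octan-1-yl acetate (target), via p-quinone methide 24 (not isolated)
Conditions: Ag2O (1.5 equiv), dry CH2Cl2 (2 mM), dark, rt; filtration
Reagents that add atoms: none
Why: On the Ag2O surface the phenol of 23 is oxidised in two one-electron stages, first to the phenoxyl radical and then, with loss of one C2 hydrogen, to p-quinone methide 24, whose exocyclic carbon is C2. The C4 hydroxyl then attacks C2 in the conjugate 1,6-sense and the six-membered ring regains aromaticity, which should make the closure irreversible in this neutral medium. The closest known reaction type is the oxidation of 4-alkyl-2-methoxyphenols to p-quinone methides with capture by an internal alcohol, the way benzyl-tetrahydrofuran lignans are turned into furofurans. Ring A closes in the 5-exo-trig mode, and its cis fusion is forced because the benzylic carbon and the C4 arm stand on the same face of ring B. C2 is under substrate control: in the reacting conformer the flat dienone turns away from C8 and the concave side of the nascent bicycle, so the aryl group should end up exo, cis to the acetate (2R). The step needs site selectivity between C2–H and the doubly activated C6–H, and it is secured because the veratryl ring has no hydroxyl for Ag2O to oxidise; the quaternary C1 also blocks tautomerisation of 24 to a styrene, and high dilution with only a small excess of oxidant holds back phenoxyl coupling and further oxidation of 25.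

Compound list
1 | vanillin | COc1cc(C=O)ccc1O | starting material
2 | 3-methoxy-4-(triisopropylsilyloxy)benzaldehyde | COc1cc(C=O)ccc1O[Si](C(C)C)(C(C)C)C(C)C | intermediate
3 | [3-methoxy-4-(triisopropylsilyloxy)phenyl]methanol | COc1cc(CO)ccc1O[Si](C(C)C)(C(C)C)C(C)C | intermediate
4 | 4-(bromomethyl)-2-methoxy-1-(triisopropylsilyloxy)benzene | COc1cc(CBr)ccc1O[Si](C(C)C)(C(C)C)C(C)C | intermediate
5 | (S)-4-benzyl-1,3-oxazolidin-2-one | O=C1N[C@@H](Cc2ccccc2)CO1 | starting material
6 | methyl 4-chloro-4-oxobutanoate | COC(=O)CCC(=O)Cl | starting material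
7 | methyl 4-[(4S)-4-benzyl-2-oxo-1,3-oxazolidin-3-yl]-4-oxobutanoate | COC(=O)CCC(=O)N1[C@@H](Cc2ccccc2)COC1=O | intermediate
8 | veratraldehyde | COc1ccc(C=O)cc1OC | starting material
9 | (Z)-dibutylboron enolate of 7 | COC(=O)C/C=C(\OB(CCCC)CCCC)N1[C@@H](Cc2ccccc2)COC1=O | intermediate
10 | methyl (3S,4S)-3-{[(4S)-4-benzyl-2-oxo-1,3-oxazolidin-3-yl]carbonyl}-4-(3,4-dimethoxyphenyl)-4-hydroxybutanoate (syn aldol) | COC(=O)C[C@@H]([C@H](O)c1ccc(OC)c(OC)c1)C(=O)N1[C@@H](Cc2ccccc2)COC1=O | intermediate
11 | (4S)-4-benzyl-3-{[(2S,3S)-2-(3,4-dimethoxyphenyl)-5-oxotetrahydrofuran-3-yl]carbonyl}-1,3-oxazolidin-2-one | O=C1C[C@H](C(=O)N2[C@@H](Cc3ccccc3)COC2=O)[C@@H](c2ccc(OC)c(OC)c2)O1 | intermediate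
12 | (2S,3S)-2-(3,4-dimethoxyphenyl)-5-oxotetrahydrofuran-3-carboperoxoic acid | O=C1C[C@H](C(=O)OO)[C@@H](c2ccc(OC)c(OC)c2)O1 | intermediate
13 | (2S,3S)-2-(3,4-dimethoxyphenyl)-5-oxotetrahydrofuran-3-carboxylic acid | O=C1C[C@H](C(=O)O)[C@@H](c2ccc(OC)c(OC)c2)O1 | intermediate
14 | (4R,5S)-5-(3,4-dimethoxyphenyl)-4-(hydroxymethyl)dihydrofuran-2(3H)-one | O=C1C[C@H](CO)[C@@H](c2ccc(OC)c(OC)c2)O1 | intermediate
15 | (4R,5S)-4-[(tert-butyldimethylsilyloxy)methyl]-5-(3,4-dimethoxyphenyl)dihydrofuran-2(3H)-one | O=C1C[C@H](CO[Si](C)(C)C(C)(C)C)[C@@H](c2ccc(OC)c(OC)c2)O1 | intermediate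
16 | lithium enolate of 15 | [Li]OC1=C[C@H](CO[Si](C)(C)C(C)(C)C)[C@@H](c2ccc(OC)c(OC)c2)O1 | intermediate
17 | (3S,4R,5S)-α-benzyl lactone, benzyl trans to the C4 arm | COc1cc(C[C@@H]2C(=O)O[C@H](c3ccc(OC)c(OC)c3)[C@H]2CO[Si](C)(C)C(C)(C)C)ccc1O[Si](C(C)C)(C(C)C)C(C)C | intermediate
18 | potassium enolate of 17 | COc1cc(CC2=C(O[K])O[C@H](c3ccc(OC)c(OC)c3)[C@H]2CO[Si](C)(C)C(C)(C)C)ccc1O[Si](C(C)C)(C(C)C)C(C)C | intermediate
19 | (3S,4R,5S)-α-benzyl-α-hydroxy lactone, hydroxyl trans to the C4 arm | COc1cc(C[C@@]2(O)C(=O)O[C@H](c3ccc(OC)c(OC)c3)[C@H]2CO[Si](C)(C)C(C)(C)C)ccc1O[Si](C(C)C)(C(C)C)C(C)C | intermediate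
20 | lactol of 19 (both anomers) | COc1cc(C[C@@]2(O)C(O)O[C@H](c3ccc(OC)c(OC)c3)[C@H]2CO[Si](C)(C)C(C)(C)C)ccc1O[Si](C(C)C)(C(C)C)C(C)C | intermediate
21 | (3S,4R,5S)-ring B tetrahydrofuran-3-ol, bis-silylated | COc1cc(C[C@@]2(O)CO[C@H](c3ccc(OC)c(OC)c3)[C@H]2CO[Si](C)(C)C(C)(C)C)ccc1O[Si](C(C)C)(C(C)C)C(C)C | intermediate
22 | (3S,4R,5S)-ring B tetrahydrofuran-3-yl acetate, bis-silylated | COc1cc(C[C@@]2(OC(C)=O)CO[C@H](c3ccc(OC)c(OC)c3)[C@H]2CO[Si](C)(C)C(C)(C)C)ccc1O[Si](C(C)C)(C(C)C)C(C)C | intermediate
23 | (3S,4R,5S)-5-(3,4-dimethoxyphenyl)-3-(4-hydroxy-3-methoxybenzyl)-4-(hydroxymethyl)tetrahydrofuran-3-yl acetate | COc1cc(C[C@@]2(OC(C)=O)CO[C@H](c3ccc(OC)c(OC)c3)[C@H]2CO)ccc1O | intermediate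
24 | p-quinone methide of 23 (exocyclic carbon = C2) | COC1=CC(=C[C@@]2(OC(C)=O)CO[C@H](c3ccc(OC)c(OC)c3)[C@H]2CO)C=CC1=O | intermediate
25 | (1S,2R,5R,6S)-6-(3,4-dimethoxyphenyl)-2-(4-hydroxy-3-methoxyphenyl)-3,7-dioxabicyclo[3.3.0]octan-1-yl acetate | COc1cc([C@H]2OC[C@@H]3[C@@H](c4ccc(OC)c(OC)c4)OC[C@]23OC(C)=O)ccc1O | target

Total step count: 15. Longest linear sequence: 12 steps (steps 4–15, from 5 and 6). Steps 1–3 are the side branch to bromide 4.

Steps most likely to fail

Step 15. Coupling of two phenoxyl radicals through the open ring position ortho to the hydroxyl may outrun loss of the C2 hydrogen, and the phenolic product may be oxidised a second time. Fallback: that position is blocked with a removable bromine, a tactic known from oxidative couplings of guaiacyl phenols.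
- Setting out from 23, NBS with catalytic i-Pr2NH in CH2Cl2 at −78 → 0 °C should brominate only the free phenol ring, ortho to its hydroxyl, to give the bromophenol F1.
- Ag2O under the conditions of step 15 should take it through the bromo quinone methide F2 to the bromo furofuran F3. There is now no coupling site, and the product is less easily oxidised.
- Hydrodebromination (H2, Pd/C, Et3N, EtOAc, rt, stopped after one equivalent of H2) removes the halogen and comes back to the route at 25.

Step 12. The lactol, slowed by the oxygen on C1, may ionise no faster than the C6–O7 benzylic ether. That would open the way to epimerisation at C6, reductive ring opening or Friedel–Crafts capture by the other arene. Fallback: O7–C8 is re-made by substitution under basic conditions, so that no Lewis acid meets C6.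
- Setting out from 19, LiBH4 in THF (0 °C → rt) reduces the lactone to the triol F4.
- TsCl in pyridine at 0 °C should sulfonylate only the primary C8 hydroxyl to give the monotosylate F5.
- On warming to 60 °C the C6 hydroxyl displaces the sulfonate (5-exo-tet). C6 is retained because no bond to it is broken, and this comes back to the route at 21.

Step 14. Once the C4 hydroxyl is free, the acetyl group may shift to it from the tertiary oxygen, or be lost, while fluoride is present. Fallback: the acetate is put on only after O3 is tied up in ring A.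
- Setting out from 21, Bu4NF in THF gives the triol F6.
- Ag2O as in step 15 converts it through the quinone methide F7 into the bridgehead alcohol F8.
- Ac2O, Et3N and DMAP at 40 °C esterify both the phenol and the tertiary alcohol to give the diacetate F9.
- Pyrrolidine in CH2Cl2 at 0 °C cleaves the aryl acetate alone by aminolysis, and the route is rejoined at 25.

Further compounds
F1 | step 15 | (3S,4R,5S)-3-(3-bromo-4-hydroxy-5-methoxybenzyl)-5-(3,4-dimethoxyphenyl)-4-(hydroxymethyl)tetrahydrofuran-3-yl acetate | COc1cc(C[C@@]2(OC(C)=O)CO[C@H](c3ccc(OC)c(OC)c3)[C@H]2CO)cc(Br)c1O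
F2 | step 15 | bromo p-quinone methide of F1 | COC1=CC(=C[C@@]2(OC(C)=O)CO[C@H](c3ccc(OC)c(OC)c3)[C@H]2CO)C=C(Br)C1=O
F3 | step 15 | (1S,2R,5R,6S)-2-(3-bromo-4-hydroxy-5-methoxyphenyl)-6-(3,4-dimethoxyphenyl)-3,7-dioxabicyclo[3.3.0]octan-1-yl acetate | COc1cc([C@H]2OC[C@@H]3[C@@H](c4ccc(OC)c(OC)c4)OC[C@]23OC(C)=O)cc(Br)c1O
F4 | step 12 | (2S,3R,4S)-3-[(tert-butyldimethylsilyloxy)methyl]-4-(3,4-dimethoxyphenyl)-2-[3-methoxy-4-(triisopropylsilyloxy)benzyl]butane-1,2,4-triol | COc1cc(C[C@@](O)(CO)[C@H](CO[Si](C)(C)C(C)(C)C)[C@H](O)c2ccc(OC)c(OC)c2)ccc1O[Si](C(C)C)(C(C)C)C(C)C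
F5 | step 12 | primary (C8) 4-methylbenzenesulfonate of F4 | COc1cc(C[C@@](O)(COS(=O)(=O)c2ccc(C)cc2)[C@H](CO[Si](C)(C)C(C)(C)C)[C@H](O)c2ccc(OC)c(OC)c2)ccc1O[Si](C(C)C)(C(C)C)C(C)C
F6 | step 14 | (3S,4R,5S)-5-(3,4-dimethoxyphenyl)-3-(4-hydroxy-3-methoxybenzyl)-4-(hydroxymethyl)tetrahydrofuran-3-ol | COc1cc(C[C@@]2(O)CO[C@H](c3ccc(OC)c(OC)c3)[C@H]2CO)ccc1O
F7 | step 14 | p-quinone methide of F6 | COC1=CC(=C[C@@]2(O)CO[C@H](c3ccc(OC)c(OC)c3)[C@H]2CO)C=CC1=O
F8 | step 14 | (1S,2R,5R,6S)-6-(3,4-dimethoxyphenyl)-2-(4-hydroxy-3-methoxyphenyl)-3,7-dioxabicyclo[3.3.0]octan-1-ol | COc1cc([C@H]2OC[C@@H]3[C@@H](c4ccc(OC)c(OC)c4)OC[C@]23O)ccc1O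
F9 | step 14 | diacetate of F8 (bridgehead acetate and aryl acetate) | COc1cc([C@H]2OC[C@@H]3[C@@H](c4ccc(OC)c(OC)c4)OC[C@]23OC(C)=O)ccc1OC(C)=O
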